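**Assumption:** the target (2-O-methylstenosporic acid, C24H30O7) has no stereocentre and is achiral, so there is no enantiomer to select. The sp3 centres in 3–5 and 10–12 are racemic and are erased on aromatisation.

## Retrosynthetic overview
1. Target 20 ⇒ benzyl ester 19 (hydrogenolysis) ⇒ depside C(=O)–O disconnection into A-ring acid 8 and benzyl olivetolate 17.
2. 8 ⇒ methyl divarate 6 (O-methylation, saponification). 17 ⇒ methyl olivetolate 13 (Bn-masked saponification, then carboxylate benzylation).
3. Each resorcylate (6, 13) ⇒ 2,4-dioxocyclohexanecarboxylate (4, 11) by bromination–dehydrobromination.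
4. Key C–C bond: intermolecular Michael addition of dimethyl malonate 2 to enone 1 or 9, followed in the same pot by Dieckmann closure.
5. Ring order: ring A (steps 1–2) and ring B (steps 5–6) are built independently and joined last (step 11).

## Route

**Step 1**
Reactants: 1 (E)-hept-3-en-2-one; 2 dimethyl malonate
Product: 4 methyl 2-hydroxy-4-oxo-6-propylcyclohex-2-ene-1-carboxylate, via Michael adduct 3 (not isolated)
Conditions: NaOMe (1.2 equiv), MeOH, rt then reflux 4 h; evaporate, H2O, ether wash; HCl to pH 2–3, 0 °C
Reagents that add atoms: none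
Why: The malonate anion adds 1,4 to the enone (intermolecular Michael addition), then the methyl-ketone enolate of 3 closes onto one ester (Dieckmann/intramolecular Claisen condensation), driven by deprotonation of the β-diketone; the two racemic sp3 centres are erased in step 2.

**Step 2**
Reactants: 4 methyl 2-hydroxy-4-oxo-6-propylcyclohex-2-ene-1-carboxylate
Product: 6 methyl 2,4-dihydroxy-6-propylbenzoate, via 3-bromo diketone 5 (not isolated)
Conditions: Br2 (1.0 equiv), DMF, 0 °C, 1 h; then 80 °C, about 12 h (monitored); aq Na2S2O3 work-up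
Reagents that add atoms: bromine, BrBr (Br is carried only by intermediate 5 and leaves again as HBr)
Why: Electrophilic bromination of the enolised β-diketone, thermal dehydrobromination and tautomerisation (bromination–dehydrobromination aromatisation) give the resorcylate, with DMF buffering the HBr so the methyl ester is kept.

**Step 3**
Reactants: 6 methyl 2,4-dihydroxy-6-propylbenzoate
Product: 7 methyl 2,4-dimethoxy-6-propylbenzoate
Conditions: MeI (4 equiv), K2CO3 (4 equiv), DMF, 40 °C (closed flask), 16 h
Reagents that add atoms: iodomethane, CI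
Why: This is a Williamson ether synthesis, and excess MeI in a dipolar aprotic solvent also methylates the chelated 2-OH.

**Step 4**
Reactants: 7 methyl 2,4-dimethoxy-6-propylbenzoate
Product: 8 2,4-dimethoxy-6-propylbenzoic acid
Conditions: KOH (10 equiv), DMSO–H2O 4:1, 100 °C, 6–12 h; then ice, 2 M HCl to pH 2 at 0 °C
Reagents that add atoms: potassium hydroxide, [K+].[OH-]
Why: Forcing saponification (BAc2) overcomes the di-ortho hindrance, nothing else in 7 is base-labile, and cold acidification avoids protodecarboxylation of the electron-rich acid.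

**Step 5**
Reactants: 9 (E)-non-3-en-2-one; 2 dimethyl malonate
Product: 11 methyl 2-hydroxy-4-oxo-6-pentylcyclohex-2-ene-1-carboxylate, via Michael adduct 10 (not isolated)
Conditions: NaOMe (1.2 equiv), MeOH, rt then reflux 4 h; evaporate, H2O, ether wash; HCl to pH 2–3, 0 °C
Reagents that add atoms: none
Why: The same intermolecular Michael addition and Dieckmann condensation cascade as in step 1 applies, and the racemic sp3 centres are erased in step 6.

**Step 6**
Reactants: 11 methyl 2-hydroxy-4-oxo-6-pentylcyclohex-2-ene-1-carboxylate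
Product: 13 methyl 2,4-dihydroxy-6-pentylbenzoate, via 3-bromo diketone 12 (not isolated)
Conditions: Br2 (1.0 equiv), DMF, 0 °C, 1 h; then 80 °C, about 12 h (monitored); aq Na2S2O3 work-up
Reagents that add atoms: bromine, BrBr (Br is carried only by intermediate 12 and leaves again as HBr)
Why: This is the same bromination–dehydrobromination aromatisation as step 2, giving methyl olivetolate.

**Step 7**
Reactants: 13 methyl 2,4-dihydroxy-6-pentylbenzoate
Product: 14 methyl 2,4-bis(benzyloxy)-6-pentylbenzoate
Conditions: BnBr (2.5 equiv), K2CO3 (4 equiv), DMF, 60 °C, 12 h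
Reagents that add atoms: benzyl bromide, BrCc1ccccc1
Why: Williamson benzylation masks both phenols, so the ester can be saponified without forming an unreactive phenoxide and without hot-base decarboxylation of a free resorcylic acid.

**Step 8**
Reactants: 14 methyl 2,4-bis(benzyloxy)-6-pentylbenzoate
Product: 15 2,4-bis(benzyloxy)-6-pentylbenzoic acid
Conditions: KOH (10 equiv), DMSO–H2O 4:1, 100 °C, 8–12 h; then ice, 2 M HCl to pH 2 at 0 °C
Reagents that add atoms: potassium hydroxide, [K+].[OH-]
Why: Forcing saponification (BAc2) cleaves the hindered ester, and the benzyl ethers are inert to hydroxide.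

**Step 9**
Reactants: 15 2,4-bis(benzyloxy)-6-pentylbenzoic acid
Product: 16 2,4-dihydroxy-6-pentylbenzoic acid (olivetolic acid)
Conditions: H2 (1 atm), 10% Pd/C, EtOAc, rt, 3 h; filter, concentrate below 30 °C
Reagents that add atoms: none
Why: Catalytic hydrogenolysis of the benzyl ethers frees the decarboxylation-prone acid under neutral conditions at room temperature.

**Step 10**
Reactants: 16 2,4-dihydroxy-6-pentylbenzoic acid
Product: 17 benzyl 2,4-dihydroxy-6-pentylbenzoate
Conditions: BnBr (1.05 equiv), KHCO3 (1.2 equiv), DMF, rt, 24 h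
Reagents that add atoms: benzyl bromide, BrCc1ccccc1
Why: Bicarbonate deprotonates only the carboxylic acid, so the SN2 O-alkylation takes place chemoselectively at the carboxylate and both phenols stay free.

**Step 11**
Reactants: 8 2,4-dimethoxy-6-propylbenzoic acid; 17 benzyl 2,4-dihydroxy-6-pentylbenzoate
Product: 19 benzyl 4-[(2,4-dimethoxy-6-propylbenzoyl)oxy]-2-hydroxy-6-pentylbenzoate, via mixed trifluoroacetic anhydride 18 (not isolated)
Conditions: TFAA (4 equiv), dry toluene, 0 °C to rt, 3–4 h; evaporate, chromatography
Reagents that add atoms: trifluoroacetic anhydride, O=C(OC(=O)C(F)(F)F)C(F)(F)F (its CF3CO group is carried only by intermediate 18; none of its atoms stays in 19)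
Why: In this mixed-anhydride esterification the electron-rich hindered acid reacts through an acylium-like species, and only the unhindered 4-OH is acylated because the 2-OH is hydrogen-bonded to the benzyl ester carbonyl.

**Step 12**
Reactants: 19 benzyl 4-[(2,4-dimethoxy-6-propylbenzoyl)oxy]-2-hydroxy-6-pentylbenzoate
Product: 20 4-[(2,4-dimethoxy-6-propylbenzoyl)oxy]-2-hydroxy-6-pentylbenzoic acid (target)
Conditions: H2 (1 atm), 10% Pd/C, EtOAc, rt, 2 h; filter, crystallise
Reagents that add atoms: none
Why: Catalytic hydrogenolysis cleaves only the benzyl ester, leaving the aryl (depside) ester, the methyl ethers and the free phenol untouched under neutral conditions.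

## Compound list
1 | (E)-hept-3-en-2-one | CCC/C=C/C(C)=O | starting material
2 | dimethyl malonate | COC(=O)CC(=O)OC | starting material
3 | dimethyl 2-(2-oxoheptan-4-yl)propanedioate (racemic; not isolated) | CCCC(CC(C)=O)C(C(=O)OC)C(=O)OC | intermediate
4 | methyl 2-hydroxy-4-oxo-6-propylcyclohex-2-ene-1-carboxylate (racemic; enol form of the 2,4-dione) | CCCC1CC(=O)C=C(O)C1C(=O)OC | intermediate
5 | methyl 3-bromo-2-hydroxy-4-oxo-6-propylcyclohex-2-ene-1-carboxylate (racemic; not isolated) | CCCC1CC(=O)C(Br)=C(O)C1C(=O)OC | intermediate
6 | methyl 2,4-dihydroxy-6-propylbenzoate (methyl divarate) | CCCc1cc(O)cc(O)c1C(=O)OC | intermediate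
7 | methyl 2,4-dimethoxy-6-propylbenzoate | CCCc1cc(OC)cc(OC)c1C(=O)OC | intermediate
8 | 2,4-dimethoxy-6-propylbenzoic acid | CCCc1cc(OC)cc(OC)c1C(=O)O | intermediate
9 | (E)-non-3-en-2-one | CCCCC/C=C/C(C)=O | starting material
10 | dimethyl 2-(2-oxononan-4-yl)propanedioate (racemic; not isolated) | CCCCCC(CC(C)=O)C(C(=O)OC)C(=O)OC | intermediate
11 | methyl 2-hydroxy-4-oxo-6-pentylcyclohex-2-ene-1-carboxylate (racemic; enol form of the 2,4-dione) | CCCCCC1CC(=O)C=C(O)C1C(=O)OC | intermediate
12 | methyl 3-bromo-2-hydroxy-4-oxo-6-pentylcyclohex-2-ene-1-carboxylate (racemic; not isolated) | CCCCCC1CC(=O)C(Br)=C(O)C1C(=O)OC | intermediate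
13 | methyl 2,4-dihydroxy-6-pentylbenzoate (methyl olivetolate) | CCCCCc1cc(O)cc(O)c1C(=O)OC | intermediate
14 | methyl 2,4-bis(benzyloxy)-6-pentylbenzoate | CCCCCc1cc(OCc2ccccc2)cc(OCc2ccccc2)c1C(=O)OC | intermediate
15 | 2,4-bis(benzyloxy)-6-pentylbenzoic acid | CCCCCc1cc(OCc2ccccc2)cc(OCc2ccccc2)c1C(=O)O | intermediate
16 | 2,4-dihydroxy-6-pentylbenzoic acid (olivetolic acid) | CCCCCc1cc(O)cc(O)c1C(=O)O | intermediate
17 | benzyl 2,4-dihydroxy-6-pentylbenzoate | CCCCCc1cc(O)cc(O)c1C(=O)OCc1ccccc1 | intermediate
18 | 2,4-dimethoxy-6-propylbenzoic trifluoroacetic anhydride (not isolated) | CCCc1cc(OC)cc(OC)c1C(=O)OC(=O)C(F)(F)F | intermediate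
19 | benzyl 4-[(2,4-dimethoxy-6-propylbenzoyl)oxy]-2-hydroxy-6-pentylbenzoate | CCCCCc1cc(OC(=O)c2c(CCC)cc(OC)cc2OC)cc(O)c1C(=O)OCc1ccccc1 | intermediate
20 | 4-[(2,4-dimethoxy-6-propylbenzoyl)oxy]-2-hydroxy-6-pentylbenzoic acid (achiral) | CCCCCc1cc(OC(=O)c2c(CCC)cc(OC)cc2OC)cc(O)c1C(=O)O | target

## Step count
- **Total steps:** 12.
- **Longest linear sequence:** 8 (steps 5, 6, 7, 8, 9, 10, 11, 12).

## Steps most likely to fail, with fallbacks

**Step 2 (aromatisation of 4).** The risks are ring over-bromination of the resorcinol formed and bromide-induced ester cleavage with decarboxylation at 80 °C. The fallback sets out from 4 and comes back at 7, skipping 6. Refluxing 4 with I2 in MeOH forms the C4 enol ether and oxidises the ring by iodination and loss of HI. This gives methyl 2-hydroxy-4-methoxy-6-propylbenzoate F1. Any dimethyl ether formed alongside is already 7. The crude material is then methylated at the remaining chelated 2-OH with MeI and K2CO3 in DMF, which converges on 7.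

**Step 6 (aromatisation of 11).** The risks are the same, and here a free resorcinol is needed, so the methanol route is not usable. The fallback sets out from 11 and comes back at 13. Over-bromination is made deliberate: 3 equiv of Br2 in AcOH at rt aromatise the ring and block both free positions. This gives crystalline methyl 3,5-dibromo-2,4-dihydroxy-6-pentylbenzoate F2. Both bromines are then removed by hydrogenolysis (H2, Pd/C, NaOAc, MeOH, rt) to give 13.

**Step 11 (depside coupling).** The risks are low conversion of the di-ortho-substituted acid, and C-acylation or trifluoroacetylation of 17 in the acidic medium. The fallback sets out from 8 and comes back at 19. It replaces acid-side (acylium) activation with a preformed acyl donor and base-side activation of the phenol. Acid 8 is converted with oxalyl chloride and catalytic DMF in CH2Cl2 into 2,4-dimethoxy-6-propylbenzoyl chloride F3, which is freed of volatiles. F3 is then added to 17 with Et3N (1.2 equiv) and DMAP (0.1 equiv) in CH2Cl2 at 0 °C to rt. The more acidic, unchelated 4-OH is acylated and gives 19.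

## Further compounds
F1 | step 2 | methyl 2-hydroxy-4-methoxy-6-propylbenzoate | CCCc1cc(OC)cc(O)c1C(=O)OC
F2 | step 6 | methyl 3,5-dibromo-2,4-dihydroxy-6-pentylbenzoate | CCCCCc1c(Br)c(O)c(Br)c(O)c1C(=O)OC
F3 | step 11 | 2,4-dimethoxy-6-propylbenzoyl chloride | CCCc1cc(OC)cc(OC)c1C(=O)Cl
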